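**The leftover.** What I want from this racemate is the right-handed substrate left behind, so I follow fractions left, not product made.

- whether the excess of right-handed substrate over left-handed substrate among what is left of the two reaches 90% by 15 min (no / yes)
- the highest excess of right-handed substrate over left-handed substrate among what is left of the two up to 15 min

| flask | left-handed substrate | right-handed substrate | solid reagent | catalyst | added ligand | remark | time |
|---|---|---|---|---|---|---|---|
| zeta | 0.13 M | 0.13 M | 0.24 M | 2 mM | 1 mM | run made earlier |  |
| delta | 0.30 M | 0.30 M | 0.24 M | 2 mM | 1 mM | run made earlier |  |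
| alpha | 0.20 M | 0.20 M | 0.24 M | 2 mM | 2 mM | run made earlier |  |
| flask | 0.20 M | 0.20 M | 0.240 M | 2.0 mM | 1.0 mM |  | 15 min |

| run | time / min | right-handed substrate / % | left-handed substrate / % | left-handed product / % |
|---|---|---|---|---|
| zeta | 1.33 | 49.5 | 30.6 | 20.2 |
| zeta | 2.00 | 48.9 | 18.8 | 31.2 |
| zeta | 3.00 | 48.4 | 8.5 | 43.4 |
| zeta | 5.00 | 47.0 | 1.7 | 48.0 |
| zeta | 8.00 | 45.3 | 0.2 | 49.5 |
| zeta | 12.0 | 42.4 | 0 | 50.7 |
| zeta | 20.0 | 38.8 | 0 | 50.5 |
| delta | 2.50 | 49.0 | 21.1 | 28.9 |
| delta | 5.00 | 48.8 | 13.6 | 36.5 |
| delta | 8.00 | 48.8 | 12.0 | 37.9 |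
| delta | 10.0 | 48.5 | 12.1 | 38.2 |
| delta | 12.0 | 48.4 | 12.3 | 38.8 |
| delta | 15.0 | 48.7 | 11.6 | 38.3 |
| delta | 20.0 | 48.6 | 11.7 | 37.9 |
| alpha | 1.33 | 49.5 | 35.4 | 14.4 |
| alpha | 2.50 | 49.4 | 20.0 | 30.0 |
| alpha | 5.00 | 47.7 | 8.1 | 41.9 |
| alpha | 10.0 | 47.2 | 2.4 | 47.2 |
| alpha | 20.0 | 45.5 | 0.3 | 49.1 |

(each reading ± 0.3 percentage points)

- catalyst is single-handed; left-handed substrate and right-handed substrate are mirror images of each other, charged as a racemate, each of them at the stated concentration
- solid reagent is a solid; its amount is given per volume of the solution
- at the start none of the solid reagent is in solution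

**Stopping point.** Delta stops with 0.238 M of substrate reacted, close to its 0.24 M of solid reagent, so I treat that solid as the limiting reagent, one per substrate.

**Selectivity factor.** Zeta at 5.00 min keeps 3.40% of its left-handed and 94.0% of its right-handed charge. The logarithm of the first fraction over the logarithm of the second is 54.6, a reading. I carry this selectivity factor to the flask.

**Reagent needed.** In the flask, an excess of 90% means a left-to-right ratio of 0.0526. The factor puts that at 94.7% of the right-handed charge, after 0.201 M of substrate has reacted, less than the 0.240 M of solid reagent charged.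

**Weak link.** The weak link is whether the flask gets there in time. Alpha has the flask's substrate charge and twice its ligand. At 1.33 min alpha keeps 35.4% left-handed where zeta keeps 30.6%, but those two runs differ in both substrate and ligand, so I assume, without a run that shows it, that the flask is no slower than alpha. Alpha's excess reads 90.3% at 10.0 min. Letting alpha's ratio fall geometrically to 20.0 min gives an estimate of 96.4% for alpha at 15 min. I commit to yes for the flask, and to about that figure for its top.

**The forecast.** It says yes and 98%, holding that “flask at 15 min resembles alpha at about 20 min”; that top stands above my estimate.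

**The flask.** The simulation answers yes, with a top of 97.4%. The flask passes 90% at 7.68 min, when right-handed substrate stands at 46.9% of the two substrates charged together.

    coupling partner + catalyst + left-handed substrate → catalyst + left-handed product (k = 170 L² mol⁻² s⁻¹)
    coupling partner + catalyst + right-handed substrate → catalyst + right-handed product (k = 3.60 L² mol⁻² s⁻¹)
    catalyst + added ligand ⇌ idle complex (K = 950 L mol⁻¹, k = 240 L mol⁻¹ s⁻¹)
    coupling partner ⇌ dormant form (K = 1.20, k = 0.100 s⁻¹)
    solid reagent ⇌ coupling partner, rate k5*(cs5 - [coupling partner]) while solid is left; crystals form when [coupling partner] > cs5 (solubility = 0.170 M, k = 0.0120 s⁻¹)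

**Factor reused.** At 15.0 min the flask keeps 1.2% of its left-handed and 91% of its right-handed charge, a factor of 46.9. In delta at 20.0 min, the 11.7% left-handed substrate and the zeta factor give 48.7% right-handed substrate, and the reading is 48.6%.

(The earlier runs and the new flask stem from a simulated flask with constants of no real substance.)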